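The route rests on one disconnection: ring A, a hexasubstituted benzene whose oxygens (C5, C7, C8a) and carbons (C4a, C6, C8) alternate, is read as three oxygen-bearing alkynes joined head to tail, two of them tied through O1–C2–C3–C4. A rhodium-catalysed [2+2+2] cycloaddition of an anti-configured 1,7-diyne (ethoxy ynone and benzylic alkynyl ether, with C2 and C3 already set in the tether) with a siloxyalkyne forms C4a–C8a, C5–C6 and C7–C8 and so closes ring A and ring C in one operation. The diyne comes from an Evans aldol adduct by chelation-controlled reduction, alkynyl ether formation and ynone installation.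

Key step: step 15

Remark: flavanone numbering (O1, C2, C3, C4, C4a, C5 to C8, C8a) is used for all intermediates; compounds 1, 2, 4, 11, 15, 21 and 25 are taken as commercial.
Remark: O3 and the three phenols are carried as benzyl ethers, because a silyl group on O3 would migrate to the neighbouring alkoxide in step 7 and aryl silyl ethers would not survive the fluoride that frees the C4 hydroxyl in step 9.

Step 1
Reactants: 1 (R)-4-benzyloxazolidin-2-one; 2 (benzyloxy)acetyl chloride
Product: 3 (R)-4-benzyl-3-[(benzyloxy)acetyl]oxazolidin-2-one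
Conditions: n-BuLi, THF, −78 °C; then 2, −78 to 0 °C
Reagents that add atoms: none
Why: N-acylation of the lithiated oxazolidinone by an acid chloride is the standard way to the imide, and no stereocentre is formed.

Step 2
Reactants: 3 (R)-4-benzyl-3-[(benzyloxy)acetyl]oxazolidin-2-one; 4 4-(benzyloxy)benzaldehyde
Product: 6 (R)-4-benzyl-3-{(2R,3S)-2-(benzyloxy)-3-[4-(benzyloxy)phenyl]-3-hydroxypropanoyl}oxazolidin-2-one, via boron enolate 5 (not isolated)
Conditions: Bu2BOTf, Et3N, CH2Cl2, −78 to 0 °C; 4, −78 to 0 °C; pH 7 buffer, MeOH, H2O2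
Reagents that add atoms: none
Why: In this Evans syn-aldol reaction the (Z)-boron enolate reacts through a chair Zimmerman–Traxler transition state on the face away from the auxiliary benzyl group, which sets the benzyloxy-bearing carbon (future C3) as R and the carbinol as S; the carbinol is corrected in steps 5 and 6.

Step 3
Reactants: 6 syn aldol adduct
Product: 7 (1S,2S)-2-(benzyloxy)-1-[4-(benzyloxy)phenyl]propane-1,3-diol
Conditions: LiBH4, MeOH (1 equiv), THF, 0 °C
Reagents that add atoms: none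
Why: Reductive cleavage of the N-acyloxazolidinone by borohydride gives the primary alcohol (future C4) and returns the auxiliary without touching either stereocentre.

Step 4
Reactants: 7 (1S,2S)-2-(benzyloxy)-1-[4-(benzyloxy)phenyl]propane-1,3-diol
Product: 8 (1S,2S)-2-(benzyloxy)-1-[4-(benzyloxy)phenyl]-3-[(triisopropylsilyl)oxy]propan-1-ol
Conditions: triisopropylsilyl chloride, imidazole, DMF, 0 °C to rt
Reagents that add atoms: triisopropylsilyl chloride, CC(C)[Si](Cl)(C(C)C)C(C)C
Why: Silylation distinguishes the primary from the hindered secondary benzylic hydroxyl, and the bulky triisopropylsilyl group is chosen because it resists migration to the alkoxide generated in step 7.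

Step 5
Reactants: 8 syn alcohol
Product: 9 (S)-2-(benzyloxy)-1-[4-(benzyloxy)phenyl]-3-[(triisopropylsilyl)oxy]propan-1-one
Conditions: Dess–Martin periodinane, NaHCO3, CH2Cl2, 0 °C to rt
Reagents that add atoms: none
Why: Dess–Martin oxidation of the benzylic alcohol under buffered conditions erases the wrongly set carbinol centre while the α-benzyloxy stereocentre is not enolised.

Step 6
Reactants: 9 (S)-2-(benzyloxy)-1-[4-(benzyloxy)phenyl]-3-[(triisopropylsilyl)oxy]propan-1-one
Product: 10 (1R,2S)-2-(benzyloxy)-1-[4-(benzyloxy)phenyl]-3-[(triisopropylsilyl)oxy]propan-1-ol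
Conditions: Zn(BH4)2, Et2O, −20 to 0 °C
Reagents that add atoms: none
Why: In this chelation-controlled ketone reduction (Cram chelate model) zinc bridges the carbonyl and the α-benzyloxy oxygen and hydride enters from the side of the α-hydrogen, which should give the anti alcohol and so sets C2 as R.

Step 7
Reactants: 10 anti alcohol; 11 trichloroethylene
Product: 14 {(2S,3R)-2-(benzyloxy)-3-[4-(benzyloxy)phenyl]-3-[(E)-(1,2-dichlorovinyl)oxy]propoxy}triisopropylsilane, via potassium alkoxide 12 (not isolated), via dichloroacetylene 13 (not isolated)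
Conditions: KH, THF, 0 °C to rt; 11, −50 °C to rt
Reagents that add atoms: none
Why: Addition of the alkoxide to dichloroacetylene formed in the flask (the trichloroethylene route to 1,2-dichlorovinyl ethers) makes the O1–C8a bond without touching the C2–O bond, so configuration is retained, and the non-migrating benzyl group on O3 keeps the alkoxide in place.

Step 8
Reactants: 14 dichlorovinyl ether; 15 4-(benzyloxy)benzyl bromide
Product: 18 {(2S,3R)-2-(benzyloxy)-3-[4-(benzyloxy)phenyl]-3-({3-[4-(benzyloxy)phenyl]prop-1-yn-1-yl}oxy)propoxy}triisopropylsilane, via chloroalkynyl ether 16 (not isolated), via lithium alkynyl ether 17 (not isolated)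
Conditions: n-BuLi (2.2 equiv), THF, −78 to −40 °C; HMPA, 15, −78 to 0 °C
Reagents that add atoms: none
Why: β-Elimination and chlorine–lithium exchange give the lithium alkynyl ether, whose SN2 C-alkylation by the reactive benzylic bromide installs the C8 benzyl group; the mixture is kept at or below 0 °C because benzylic alkynyl ethers rearrange sigmatropically on heating.

Step 9
Reactants: 18 silyl-protected alkynyl ether
Product: 19 (2S,3R)-2-(benzyloxy)-3-[4-(benzyloxy)phenyl]-3-({3-[4-(benzyloxy)phenyl]prop-1-yn-1-yl}oxy)propan-1-ol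
Conditions: TBAF, THF, 0 °C to rt
Reagents that add atoms: none
Why: Fluoride-mediated desilylation frees the C4 hydroxyl, and the only silyl group present is the one to be removed while benzyl ethers and the base-stable alkynyl ether are inert.

Step 10
Reactants: 19 primary alcohol
Product: 20 (2R,3R)-2-(benzyloxy)-3-[4-(benzyloxy)phenyl]-3-({3-[4-(benzyloxy)phenyl]prop-1-yn-1-yl}oxy)propanal
Conditions: Dess–Martin periodinane, NaHCO3, CH2Cl2, 0 °C; used crude
Reagents that add atoms: none
Why: Buffered Dess–Martin oxidation gives the aldehyde under non-acidic conditions that the acid-labile alkynyl ether tolerates, and immediate use avoids epimerisation at C3 or β-elimination.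

Step 11
Reactants: 20 aldehyde; 21 ethoxyacetylene
Product: 23 (3RS,4S,5R)-4-(benzyloxy)-5-[4-(benzyloxy)phenyl]-5-({3-[4-(benzyloxy)phenyl]prop-1-yn-1-yl}oxy)-1-ethoxypent-1-yn-3-ol, via lithium ethoxyacetylide 22 (not isolated)
Conditions: 21, n-BuLi, THF, −78 °C; then 20, −78 °C; aqueous NaHCO3
Reagents that add atoms: none
Why: 1,2-Addition of the lithium acetylide to the aldehyde at −78 °C is faster than enolisation and forms the C4–C4a bond; the new carbinol centre arises as a mixture, which is irrelevant because step 12 removes it.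

Step 12
Reactants: 23 propargylic alcohol
Product: 24 (4R,5R)-4-(benzyloxy)-5-[4-(benzyloxy)phenyl]-5-({3-[4-(benzyloxy)phenyl]prop-1-yn-1-yl}oxy)-1-ethoxypent-1-yn-3-one
Conditions: MnO2, CH2Cl2, 0 °C to rt
Reagents that add atoms: none
Why: Oxidation of the propargylic alcohol by MnO2 under neutral conditions gives the ynone and avoids the acid-induced Meyer–Schuster rearrangement of ethoxyethynyl carbinols.

Step 13
Reactants: 15 4-(benzyloxy)benzyl bromide; 25 ethynylmagnesium bromide
Product: 26 1-(benzyloxy)-4-(prop-2-yn-1-yl)benzene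
Conditions: 25 (3 equiv), CuBr (cat.), THF, 0 °C to rt
Reagents that add atoms: none
Why: Copper-catalysed substitution of a benzylic bromide by an alkynyl Grignard reagent is an established sp–sp3 coupling, and the excess of 25 suppresses a second alkylation.

Step 14
Reactants: 26 1-(benzyloxy)-4-(prop-2-yn-1-yl)benzene
Product: 29 ({3-[4-(benzyloxy)phenyl]prop-1-yn-1-yl}oxy)triisopropylsilane, via lithium acetylide 27 (not isolated), via lithium ynolate 28 (not isolated)
Conditions: LiN(SiMe3)2, THF, −78 °C; t-BuOOLi (from t-BuOOH and LiN(SiMe3)2), −78 to 0 °C; triisopropylsilyl triflate, −78 to 0 °C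
Reagents that add atoms: tert-butyl hydroperoxide, CC(C)(C)OO; triisopropylsilyl trifluoromethanesulfonate, CC(C)[Si](OS(=O)(=O)C(F)(F)F)(C(C)C)C(C)C
Why: Oxygen transfer from lithium tert-butyl peroxide to the lithium acetylide (acetylide oxidation to an ynolate) followed by O-silylation with the bulky silyl triflate is the known access to siloxyalkynes from terminal alkynes.

Step 15
Reactants: 24 anti-configured ethoxy ynone–alkynyl ether 1,7-diyne; 29 siloxyalkyne
Product: 30 (2R,3R)-3-(benzyloxy)-6,8-bis[4-(benzyloxy)benzyl]-2-[4-(benzyloxy)phenyl]-5-ethoxy-7-[(triisopropylsilyl)oxy]chroman-4-one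
Conditions: [Rh(C8H12)2]BF4 (10 mol %), 2,2'-bis(diphenylphosphino)biphenyl (10 mol %), activated with H2 then Ar; 29 (3 equiv), CH2Cl2, rt; slow addition of 24
Reagents that add atoms: none
Why: Proposed new method: the cationic monovalent rhodium bisphosphine complex should couple the two alkynes of 24 oxidatively to a rhodacyclopentadiene (C4a–C8a bond), into which 29 inserts before reductive elimination forms C5–C6 and C7–C8, the closest known reaction type being the rhodium-catalysed [2+2+2] cycloaddition of 1,6- and 1,7-diynes with monoalkynes, alkynyl ethers included, to fused benzenes, whereas three oxygen-substituted alkynes giving a chromanone have not been shown. Ring C closes as a six-membered ring by the tether-enforced oxidative coupling of C4a with C8a, and ring A closes by alkyne insertion and reductive elimination as the formal [2+2+2] benzannulation. No new stereocentre is formed, and C2 and C3 lie in the tether with no bond to them broken. The step needs head-to-tail orientation of 29 and cross-reaction over self-coupling: the orientation should follow from matched polarity (the nucleophilic benzyl-bearing carbon of 29 joins the electrophilic ethoxy-bearing C5 of the ynone, its oxygen-bearing carbon joins the nucleophilic C8) and from the bulk of the triisopropylsilyloxy group, while slow addition of 24 to catalyst and excess 29 at room temperature should suppress diyne dimerisation and spare the heat-sensitive benzylic alkynyl ether.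

Step 16
Reactants: 30 cycloadduct
Product: 31 (2R,3R)-3-(benzyloxy)-6,8-bis[4-(benzyloxy)benzyl]-2-[4-(benzyloxy)phenyl]-5-ethoxy-7-hydroxychroman-4-one
Conditions: TBAF, AcOH, THF, 0 °C
Reagents that add atoms: none
Why: Fluoride cleaves the aryl silyl ether at O7 (desilylation), and the acetic acid buffer prevents base-induced opening of ring C or epimerisation at C3.

Step 17
Reactants: 31 7-hydroxy flavanonol
Product: 32 gericudranin D
Conditions: BCl3, pentamethylbenzene, CH2Cl2, −78 to 0 °C; MeOH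
Reagents that add atoms: none
Why: Lewis-acid ether cleavage by BCl3 should remove the four benzyl groups (the benzyl cation being trapped by pentamethylbenzene) and the 5-O-ethyl group, which is activated by chelation to the C4 carbonyl, at temperatures where C2 and C3 are not epimerised.

Compound list
1 | (R)-4-benzyloxazolidin-2-one | O=C1N[C@H](Cc2ccccc2)CO1 | starting material
2 | (benzyloxy)acetyl chloride | O=C(Cl)COCc1ccccc1 | starting material
3 | (R)-4-benzyl-3-[(benzyloxy)acetyl]oxazolidin-2-one | O=C(COCc1ccccc1)N1[C@H](Cc2ccccc2)COC1=O | intermediate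
4 | 4-(benzyloxy)benzaldehyde | O=Cc1ccc(OCc2ccccc2)cc1 | starting material
5 | (Z)-dibutylboron enolate of 3 (not isolated) | CCCCB(CCCC)O/C(=C\OCc1ccccc1)N1[C@H](Cc2ccccc2)COC1=O | intermediate
6 | (R)-4-benzyl-3-{(2R,3S)-2-(benzyloxy)-3-[4-(benzyloxy)phenyl]-3-hydroxypropanoyl}oxazolidin-2-one | O=C(N1[C@H](Cc2ccccc2)COC1=O)[C@H](OCc1ccccc1)[C@@H](O)c1ccc(OCc2ccccc2)cc1 | intermediate
7 | (1S,2S)-2-(benzyloxy)-1-[4-(benzyloxy)phenyl]propane-1,3-diol | OC[C@H](OCc1ccccc1)[C@@H](O)c1ccc(OCc2ccccc2)cc1 | intermediate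
8 | (1S,2S)-2-(benzyloxy)-1-[4-(benzyloxy)phenyl]-3-[(triisopropylsilyl)oxy]propan-1-ol | CC(C)[Si](C(C)C)(C(C)C)OC[C@H](OCc1ccccc1)[C@@H](O)c1ccc(OCc2ccccc2)cc1 | intermediate
9 | (S)-2-(benzyloxy)-1-[4-(benzyloxy)phenyl]-3-[(triisopropylsilyl)oxy]propan-1-one | CC(C)[Si](C(C)C)(C(C)C)OC[C@H](OCc1ccccc1)C(=O)c1ccc(OCc2ccccc2)cc1 | intermediate
10 | (1R,2S)-2-(benzyloxy)-1-[4-(benzyloxy)phenyl]-3-[(triisopropylsilyl)oxy]propan-1-ol | CC(C)[Si](C(C)C)(C(C)C)OC[C@H](OCc1ccccc1)[C@H](O)c1ccc(OCc2ccccc2)cc1 | intermediate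
11 | trichloroethylene | ClC=C(Cl)Cl | starting material
12 | potassium alkoxide of 10 (not isolated) | CC(C)[Si](C(C)C)(C(C)C)OC[C@H](OCc1ccccc1)[C@H]([O-])c1ccc(OCc2ccccc2)cc1.[K+] | intermediate
13 | dichloroacetylene (not isolated) | ClC#CCl | intermediate
14 | {(2S,3R)-2-(benzyloxy)-3-[4-(benzyloxy)phenyl]-3-[(E)-(1,2-dichlorovinyl)oxy]propoxy}triisopropylsilane | CC(C)[Si](C(C)C)(C(C)C)OC[C@H](OCc1ccccc1)[C@H](O/C(Cl)=C\Cl)c1ccc(OCc2ccccc2)cc1 | intermediate
15 | 4-(benzyloxy)benzyl bromide | BrCc1ccc(OCc2ccccc2)cc1 | starting material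
16 | {(2S,3R)-2-(benzyloxy)-3-[4-(benzyloxy)phenyl]-3-[(chloroethynyl)oxy]propoxy}triisopropylsilane (not isolated) | CC(C)[Si](C(C)C)(C(C)C)OC[C@H](OCc1ccccc1)[C@H](OC#CCl)c1ccc(OCc2ccccc2)cc1 | intermediate
17 | lithium acetylide of the ethynyl ether of 10 (not isolated) | CC(C)[Si](C(C)C)(C(C)C)OC[C@H](OCc1ccccc1)[C@H](OC#C[Li])c1ccc(OCc2ccccc2)cc1 | intermediate
18 | {(2S,3R)-2-(benzyloxy)-3-[4-(benzyloxy)phenyl]-3-({3-[4-(benzyloxy)phenyl]prop-1-yn-1-yl}oxy)propoxy}triisopropylsilane | CC(C)[Si](C(C)C)(C(C)C)OC[C@H](OCc1ccccc1)[C@H](OC#CCc1ccc(OCc2ccccc2)cc1)c1ccc(OCc2ccccc2)cc1 | intermediate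
19 | (2S,3R)-2-(benzyloxy)-3-[4-(benzyloxy)phenyl]-3-({3-[4-(benzyloxy)phenyl]prop-1-yn-1-yl}oxy)propan-1-ol | OC[C@H](OCc1ccccc1)[C@H](OC#CCc1ccc(OCc2ccccc2)cc1)c1ccc(OCc2ccccc2)cc1 | intermediate
20 | (2R,3R)-2-(benzyloxy)-3-[4-(benzyloxy)phenyl]-3-({3-[4-(benzyloxy)phenyl]prop-1-yn-1-yl}oxy)propanal | O=C[C@H](OCc1ccccc1)[C@H](OC#CCc1ccc(OCc2ccccc2)cc1)c1ccc(OCc2ccccc2)cc1 | intermediate
21 | ethoxyacetylene | CCOC#C | starting material
22 | lithium ethoxyacetylide (not isolated) | CCOC#C[Li] | intermediate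
23 | (3RS,4S,5R)-4-(benzyloxy)-5-[4-(benzyloxy)phenyl]-5-({3-[4-(benzyloxy)phenyl]prop-1-yn-1-yl}oxy)-1-ethoxypent-1-yn-3-ol | CCOC#CC(O)[C@H](OCc1ccccc1)[C@H](OC#CCc1ccc(OCc2ccccc2)cc1)c1ccc(OCc2ccccc2)cc1 | intermediate
24 | (4R,5R)-4-(benzyloxy)-5-[4-(benzyloxy)phenyl]-5-({3-[4-(benzyloxy)phenyl]prop-1-yn-1-yl}oxy)-1-ethoxypent-1-yn-3-one | CCOC#CC(=O)[C@H](OCc1ccccc1)[C@H](OC#CCc1ccc(OCc2ccccc2)cc1)c1ccc(OCc2ccccc2)cc1 | intermediate
25 | ethynylmagnesium bromide | C#C[Mg]Br | starting material
26 | 1-(benzyloxy)-4-(prop-2-yn-1-yl)benzene | C#CCc1ccc(OCc2ccccc2)cc1 | intermediate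
27 | lithium acetylide of 26 (not isolated) | [Li]C#CCc1ccc(OCc2ccccc2)cc1 | intermediate
28 | lithium 3-[4-(benzyloxy)phenyl]prop-1-yn-1-olate (not isolated) | [Li]OC#CCc1ccc(OCc2ccccc2)cc1 | intermediate
29 | ({3-[4-(benzyloxy)phenyl]prop-1-yn-1-yl}oxy)triisopropylsilane | CC(C)[Si](C(C)C)(C(C)C)OC#CCc1ccc(OCc2ccccc2)cc1 | intermediate
30 | (2R,3R)-3-(benzyloxy)-6,8-bis[4-(benzyloxy)benzyl]-2-[4-(benzyloxy)phenyl]-5-ethoxy-7-[(triisopropylsilyl)oxy]chroman-4-one | O=C1c2c(OCC)c(Cc3ccc(OCc4ccccc4)cc3)c(O[Si](C(C)C)(C(C)C)C(C)C)c(Cc3ccc(OCc4ccccc4)cc3)c2O[C@H](c2ccc(OCc3ccccc3)cc2)[C@H]1OCc1ccccc1 | intermediate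
31 | (2R,3R)-3-(benzyloxy)-6,8-bis[4-(benzyloxy)benzyl]-2-[4-(benzyloxy)phenyl]-5-ethoxy-7-hydroxychroman-4-one | O=C1c2c(OCC)c(Cc3ccc(OCc4ccccc4)cc3)c(O)c(Cc3ccc(OCc4ccccc4)cc3)c2O[C@H](c2ccc(OCc3ccccc3)cc2)[C@H]1OCc1ccccc1 | intermediate
32 | gericudranin D, (2R,3R)-3,5,7-trihydroxy-6,8-bis(4-hydroxybenzyl)-2-(4-hydroxyphenyl)chroman-4-one | O=C1c2c(O)c(Cc3ccc(O)cc3)c(O)c(Cc3ccc(O)cc3)c2O[C@H](c2ccc(O)cc2)[C@H]1O | target

Total step count: 17. Longest linear sequence: 15 steps (steps 1 to 12, then 15 to 17).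

Steps most likely to fail

Step 15. The siloxyalkyne may insert in the reversed orientation, the diyne may couple with itself, or the push–pull ynone may be lost to rhodium-induced rearrangement before cyclisation. The fallback uses only known chemistry, sets out from 15 and 4 and comes back to the route at 32. Twofold C-benzylation of commercial 2,4,6-trihydroxyacetophenone with 15 (NaOMe, MeOH) should give 1-{3,5-bis[4-(benzyloxy)benzyl]-2,4,6-trihydroxyphenyl}ethan-1-one F1. Threefold methoxymethylation (NaH, MOMCl, DMF) gives the tris(methoxymethyl) ether F2. Claisen–Schmidt condensation with 4 (KOH, EtOH) gives the (E)-chalcone F3. Julia–Colonna epoxidation (poly-L-leucine, urea–H2O2, DBU, THF) gives the (αR,βS)-epoxy ketone F4. HCl in MeOH/THF removes the methoxymethyl groups, and the freed 2'-hydroxyl opens the epoxide at the benzylic carbon with inversion (6-endo) to give the tri-O-benzyl ether of gericudranin D F5. Hydrogenolysis (H2, Pd/C, EtOAc/MeOH) then gives 32.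

Step 8. C-Alkylation of the lithium alkynyl ether may be slow, and the basic medium may isomerise the skipped aryl alkyne to an allenyl ether or metallate it further. The fallback sets out from 14 and comes back at 18, replacing the SN2 alkylation by a palladium-catalysed cross-coupling. Treatment of 14 with n-BuLi and a methanol quench at −78 °C gives the isolable terminal alkynyl ether {(2S,3R)-2-(benzyloxy)-3-[4-(benzyloxy)phenyl]-3-(ethynyloxy)propoxy}triisopropylsilane F6. Relithiation and transmetallation with ZnBr2 give the alkynylzinc bromide F7, and Negishi coupling with 15 under PdCl2[(2-Ph2PC6H4)2O] (divalent palladium precatalyst, THF, rt) gives 18.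

Step 17. Six ether cleavages under one Lewis acid may be accompanied by ionisation of the C2–O1 bond of the 4'-oxygenated flavanonol (opening of ring C, epimerisation at C2) or by incomplete loss of the ethyl group. The fallback sets out from 31 and comes back at 32. Hydrogenolysis (H2, Pd(OH)2/C, EtOAc/MeOH) removes the four benzyl groups under neutral conditions to give 5-O-ethylgericudranin D F8. The single chelated ethyl ether is then cleaved with BCl3 (CH2Cl2, 0 °C) to give 32.

Further compounds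
F1 | step 15 | 1-{3,5-bis[4-(benzyloxy)benzyl]-2,4,6-trihydroxyphenyl}ethan-1-one | CC(=O)c1c(O)c(Cc2ccc(OCc3ccccc3)cc2)c(O)c(Cc2ccc(OCc3ccccc3)cc2)c1O
F2 | step 15 | 1-{3,5-bis[4-(benzyloxy)benzyl]-2,4,6-tris(methoxymethoxy)phenyl}ethan-1-one | CC(=O)c1c(OCOC)c(Cc2ccc(OCc3ccccc3)cc2)c(OCOC)c(Cc2ccc(OCc3ccccc3)cc2)c1OCOC
F3 | step 15 | (E)-1-{3,5-bis[4-(benzyloxy)benzyl]-2,4,6-tris(methoxymethoxy)phenyl}-3-[4-(benzyloxy)phenyl]prop-2-en-1-one | O=C(/C=C/c1ccc(OCc2ccccc2)cc1)c1c(OCOC)c(Cc2ccc(OCc3ccccc3)cc2)c(OCOC)c(Cc2ccc(OCc3ccccc3)cc2)c1OCOC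
F4 | step 15 | {3,5-bis[4-(benzyloxy)benzyl]-2,4,6-tris(methoxymethoxy)phenyl}{(2R,3S)-3-[4-(benzyloxy)phenyl]oxiran-2-yl}methanone | O=C([C@@H]1O[C@H]1c1ccc(OCc2ccccc2)cc1)c1c(OCOC)c(Cc2ccc(OCc3ccccc3)cc2)c(OCOC)c(Cc2ccc(OCc3ccccc3)cc2)c1OCOC
F5 | step 15 | (2R,3R)-6,8-bis[4-(benzyloxy)benzyl]-2-[4-(benzyloxy)phenyl]-3,5,7-trihydroxychroman-4-one | O=C1c2c(O)c(Cc3ccc(OCc4ccccc4)cc3)c(O)c(Cc3ccc(OCc4ccccc4)cc3)c2O[C@H](c2ccc(OCc3ccccc3)cc2)[C@H]1O
F6 | step 8 | {(2S,3R)-2-(benzyloxy)-3-[4-(benzyloxy)phenyl]-3-(ethynyloxy)propoxy}triisopropylsilane | CC(C)[Si](C(C)C)(C(C)C)OC[C@H](OCc1ccccc1)[C@H](OC#C)c1ccc(OCc2ccccc2)cc1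
F7 | step 8 | alkynylzinc bromide derived from F6 | CC(C)[Si](C(C)C)(C(C)C)OC[C@H](OCc1ccccc1)[C@H](OC#C[Zn]Br)c1ccc(OCc2ccccc2)cc1
F8 | step 17 | (2R,3R)-5-ethoxy-3,7-dihydroxy-6,8-bis(4-hydroxybenzyl)-2-(4-hydroxyphenyl)chroman-4-one | O=C1c2c(OCC)c(Cc3ccc(O)cc3)c(O)c(Cc3ccc(O)cc3)c2O[C@H](c2ccc(O)cc2)[C@H]1O
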